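Read the flask when 30% of its Sbt has gone; the charges, earlier runs and questions stand here.

all flasks: Cat 0.27 mol%

|  | Sbt | Rea | remark |
|---|---|---|---|
| cedar | 1.5 M | 0.30 equiv | run made earlier |
| maple | 1.5 M | 0.45 equiv | run made earlier |
| ash | 2.2 M | 0.60 equiv | run made earlier |
| flask | 1.5 M | 0.600 equiv |  |

| run | time / min | Tgt / % | Sbt / % |
|---|---|---|---|
| cedar | 2.00 | 7.7 | 91.2 |
| cedar | 5.00 | 15.2 | 80.5 |
| cedar | 10.0 | 24.2 | 70.2 |
| cedar | 15.0 | 29.0 | 61.1 |
| maple | 4.00 | 17.5 | 79.4 |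
| maple | 8.00 | 31.6 | 62.4 |
| maple | 10.0 | 34.3 | 57.9 |
| maple | 15.0 | 39.5 | 46.0 |
| ash | 4.00 | 27.6 | 67.2 |
| ash | 8.00 | 44.9 | 43.6 |
| ash | 10.0 | 49.6 | 35.5 |
| ash | 15.0 | 57.5 | 24.1 |

(each reading ± 1 percentage point)

- steps thought possible: Sbt + Rea.Cat <-> Imd; Sbt + Bpr -> Sbt.Bpr; 2 Cat <-> Oth; Imd -> Bpr + Imd2; Rea + Cat -> Rea.Cat; Imd2 -> Cat + Tgt

- apparent order in Cat when 30% of the Sbt are converted (percent change of the rate of making Tgt for one percent more Cat charged)
- apparent order in Rea when 30% of the Sbt are converted (percent change of the rate of making Tgt for one percent more Rea charged)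

Expect this in the flask at that moment. In maple at 8.00 min, Tgt was 84.0% of the Sbt lost, so take 25.2% of the Sbt charged as Tgt. Count one Rea for each Tgt, and cRea falls from 0.900 M to 0.522 M. The ratio of cRea charged to cRea left is 1.72; call it the leverage.

Weigh Rea, the limiting reagent, with care: one percent more on its charge moves cRea left by 1.72 percent.

Now go to logarithms. Near this conversion, cRea left is 0.0870 M in cedar and 0.297 M in maple, which is 0.533 in powers of ten. The rate of making Tgt, read across neighbouring readings, rises by 0.407. The quotient gives an exponent of 0.764 on cRea left. Multiply it by the leverage and commit to 1.32 for Rea. Give no figure for Cat, because cedar, maple and ash share 0.27 mol%.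

The forecast gave 0.5 for Cat and 1.5 for Rea, higher than this reckoning, holding that “Rea + Cat looks turnover-limiting”.

The flask gives 0.79 for Cat and 1.3 for Rea.

    Sbt + Rea.Cat ⇌ Imd (K = 0.600 M⁻¹, k = 3.30 M⁻¹ s⁻¹)
    Sbt + Bpr → Sbt.Bpr (k = 7.90 × 10⁻⁴ M⁻¹ s⁻¹)
    2 Cat ⇌ Oth (K = 100 M⁻¹, k = 5.60 M⁻¹ s⁻¹)
    Imd → Bpr + Imd2 (k = 27.0 s⁻¹)
    Rea + Cat → Rea.Cat (k = 1.10 M⁻¹ s⁻¹)
    Imd2 → Cat + Tgt (k = 1.40 s⁻¹)

Divide 1.3 by the leverage and the exponent on cRea left in the flask is 0.745, beside 0.71 for one percent on the rate constant of Rea + Cat turning into Rea.Cat. With twice the Rea charged, the leverage falls to 1.27, and the rate gains a factor of 1.88. In the flask, Rea + Cat turning into Rea.Cat and Imd turning into Bpr + Imd2 had half their turnover up to 12.0 min behind them at 4.15 min and 4.16 min, while Rea fell from 86.4% at 1.20 min to 19.2% at 12.0 min. Sbt + Bpr then went on in the flask: at 120 min, Rea stood at 0%, and Sbt.Bpr had grown from 12.0% to 37.2%.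

All runs stem from a simulated flask for an exercise, and the scatter is random.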